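## Structural features

The target is a dihydroflavonol: a chroman-4-one (ring C: O1, C2, C3, C4, fused through C4a/C8a to the benzene ring A) that carries a 4-hydroxy-3-methoxyphenyl ring (ring B) on C2 through the single C2–C1' bond and a hydroxyl on C3 (flavonoid numbering throughout). Ring A is fully differentiated: 5-OH hydrogen-bonded to the C4 carbonyl, a prenyl chain on C6, 7-OMe and H on C8. The only stereocentres, C2 (R) and C3 (R), are adjacent and trans, with aryl and hydroxyl both equatorial. Both are labile. C3–H is α to the ketone, and enolisation opens the O1–C2 bond by E1cB (retro-oxa-Michael) or leads on to the flavonol. The free 4'-OH allows reversible O1–C2 cleavage through a para-quinone methide, so base must be avoided once the phenols are free. The prenyl group is sensitive to acid (cyclisation onto the 5-OH), to epoxidising oxidants and to hydrogenation, which excludes benzyl protection. The real difficulty is twofold: absolute control of the C2/C3 pair in a ring that tolerates little base, and the regiochemistry of ring A (6- versus 8-prenyl, 5-OH versus O1), which is ambiguous whenever the heterocycle is closed onto a 2',6'-dioxygenated aryl ketone. The key step exploits the fact that C2 and C3 are the β- and α-carbons of the vinylogous ester O1–C2=C3–C4=O of the corresponding chromone, and that ring B hangs on C2 by one C–C bond. Ring B can therefore be delivered as an aryl nucleophile to the flat, achiral A/C bicycle under catalyst control, and the C3 enolate carbon is the site that then takes up the oxygen.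

## Logic of the disconnections

**19 ⇒ 17 + 18.** The C2''=C3'' double bond of the side chain on C6 is cut (cross-metathesis retron). The trisubstituted olefin is the one group that tolerates neither the acid of the deprotection nor electrophilic oxidants, whereas a terminal allyl group tolerates both and can be placed on C6 without isomers. The gain is that the fragile group is made last in one step. The demand is a metathesis that runs on free phenols and an α-ketol under neutral conditions without moving the double bond.

**17 ⇒ 16.** The two O–CH2OMe bonds on O5 and O4' are cut. Phenoxides must not exist while C2 and C3 are being set (para-quinone methide from O4', chelated O5 anion). The demand on the forward step is acid only, never base.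

**16 ⇒ 13 + 14 (through 15).** The C3–O bond is cut. C3 is the enolate carbon of the ketone left by the key step, and the aryl group on C2 directs the oxygen to the opposite face, which gives the trans pair. This removes the second stereocentre and leaves a compound with one. The forward step must form and quench 15 cold so that O1–C2 does not open, and must use an oxidant that ignores the allyl group.

**13 ⇒ 10 + 12 (key disconnection).** The C2–C1' bond is cut, the only C–C bond that links ring B to the A/C bicycle. The cut turns the stereogenic sp3 carbon C2 into the β-carbon of a flat, achiral partner, so the absolute configuration is introduced by a catalyst at the moment the two halves are joined, and every stereocentre of 19 derives from this one event. The gain is two achiral fragments of similar size and a ring-A pattern that is settled before, and independently of, the stereochemistry. In one sentence: a catalytic enantioselective 1,4-addition of the ring-B boron reagent 12 to the preformed A/C bicycle 10. The demands are enantioface control, 1,4-selectivity on an electron-rich vinylogous ester, and conditions mild enough that 13 does not racemise by ring opening.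

**12 ⇒ 11 + 9.** The O4'–CH2OMe bond is cut. A free phenol para to boron would become a phenoxide under the coupling and enolate conditions. The forward step is a routine etherification that must leave the C–B bond alone.

**10 ⇒ 8 + 9.** The O5–CH2OMe bond is cut. The chelated 5-OH would consume base and deactivate the C4 carbonyl in the two steps that follow. The forward step must alkylate a hindered, hydrogen-bonded phenol.

**8 ⇒ 6 (through 7).** The C6–CH2 bond is cut and the allyl group is returned to O5 ([3,3] retron). C6 is the only ortho position of O5 that carries hydrogen (the other is the ring-fusion carbon C4a), so the rearrangement can deliver the chain only to C6 and the 6- versus 8-problem does not arise. The demand is a thermal step that the pyranone survives.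

**6 ⇒ 4 + 5.** The O5–allyl bond is cut. 4 has a single hydroxyl, so no selectivity is needed.

**4 ⇒ 1 + 2 (through 3).** The O1–C2 and C2–C3 bonds of the pyranone are cut; C2 is a one-carbon unit at the oxidation level of formic acid. 1 has a mirror plane, so its two hydroxyls are equivalent: whichever closes, the other becomes the 5-OH. The differentiation of O1 from O5 is thus settled in the first step.

## Other disconnections considered

**Alternative 1:** the first idea is to cut O1–C2 and form it by opening an epoxide. The chalcone (E)-1-[3-allyl-4-methoxy-2,6-bis(methoxymethoxy)phenyl]-3-[3-methoxy-4-(methoxymethoxy)phenyl]prop-2-en-1-one A1 would be epoxidised enantioselectively (Juliá–Colonna conditions) to the (2R,3S)-epoxy ketone A2. Acid would then free the phenols and close ring C by 6-endo attack at the benzylic carbon with inversion, arriving at 17. The chosen plan is preferred on three grounds.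
- The acid that frees the nucleophilic phenol of A2 also frees the second ortho oxygen, which is equally labile. Closure through the wrong oxygen would put the allyl group on C8; in the chosen route one of the two oxygens is already O1 from step 1.
- The benzylic carbon of A2 carries a para-oxygenated aryl group, so the opening is expected to have carbocation character, with erosion at C2 and competing 5-exo closure or aryl migration.
- The stereocentres would be made on an open chain and then have to survive a ring closure, instead of being made on the finished ring.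

**Alternative 2:** cut C3–C4 and form it by an NHC-catalysed intramolecular crossed benzoin reaction of the dialdehyde 3-allyl-4-methoxy-2-(methoxymethoxy)-6-{1-[3-methoxy-4-(methoxymethoxy)phenyl]-2-oxoethoxy}benzaldehyde A3. The α-aryloxy aldehyde centre of A3 would epimerise freely, so a chiral carbene could in principle set C2 and C3 together in a dynamic kinetic sense. The plan is not preferred for these reasons.
- The Breslow intermediate would have to form at the aromatic aldehyde, which is electron-rich and flanked by two ortho substituents, while the unhindered aliphatic aldehyde stays the acceptor. The reversed polarity would place the hydroxyl on C4 and the carbonyl on C3.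
- A Breslow intermediate at the aliphatic aldehyde has the ring-A aryloxide as a β-leaving group, and its loss would destroy the O1–C2 bond.
- A3 would take more steps to make than the whole chosen route.

**Alternative 3:** cut O1–C2 and C4–C4a. The phenol 4-allyl-3-methoxy-5-(methoxymethoxy)phenol A4 would open the glycidic ester methyl (2R,3S)-3-[3-methoxy-4-(methoxymethoxy)phenyl]oxirane-2-carboxylate A5 at the benzylic carbon to give the ether methyl (2R,3R)-3-[4-allyl-3-methoxy-5-(methoxymethoxy)phenoxy]-2-hydroxy-3-[3-methoxy-4-(methoxymethoxy)phenyl]propanoate A6. Its acid would close ring C by intramolecular Friedel–Crafts acylation. The plan is not preferred for these reasons.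
- The ring of A4 offers two open positions ortho to the ether oxygen, so the acylation has the same regiochemical ambiguity that the chosen route avoids.
- The acylation needs strong acid, under which the benzylic C–O bond of A6 (para-oxygenated aryl, aryloxide leaving group) should ionise and the MOM ethers should fall off.
- The opening of A5 by a phenoxide has to compete with attack at the carbon next to the ester and with an SN1 course.

Key step: step 6

Remark: 1 and 11 are taken as commercial. The (S)-ligand in step 6 is assigned on the assumption that the chromone binds to rhodium as 2-cyclohexenone does in the usual quadrant model; the sense is a property of the ligand enantiomer, and both enantiomers are available.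

## Route

**Step 1**
Reactants: 1 2',6'-dihydroxy-4'-methoxyacetophenone; 2 N,N-dimethylformamide dimethyl acetal
Product: 4 5-hydroxy-7-methoxy-4H-chromen-4-one, via enaminone 3 (not isolated)
Conditions: 2 (2.5 equiv), toluene, 95 °C; then conc. HCl, CH2Cl2, 40 °C
Reagents that add atoms: N,N-dimethylformamide dimethyl acetal (2), COC(OC)N(C)C
Why: Condensation of the methyl ketone with the amide acetal gives the enaminone, and acid then promotes conjugate addition of an ortho-hydroxyl and loss of dimethylamine (enaminone chromone annulation). The two hydroxyls of 1 are equivalent by symmetry, so only one chromone can form and the other hydroxyl becomes the 5-OH.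

**Step 2**
Reactants: 4 5-hydroxy-7-methoxy-4H-chromen-4-one; 5 allyl bromide
Product: 6 5-(allyloxy)-7-methoxy-4H-chromen-4-one
Conditions: 5 (1.5 equiv), K2CO3 (2 equiv), DMF, 60 °C
Reagents that add atoms: allyl bromide (5), C=CCBr
Why: Williamson etherification of the only hydroxyl; warming in DMF overcomes the hydrogen bond to the C4 carbonyl, and the pyranone is stable to carbonate.

**Step 3**
Reactants: 6 5-(allyloxy)-7-methoxy-4H-chromen-4-one
Product: 8 6-allyl-5-hydroxy-7-methoxy-4H-chromen-4-one, via ortho-dienone 7 (not isolated)
Conditions: N,N-diethylaniline, 200 °C (sealed tube)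
Reagents that add atoms: none
Why: Aromatic Claisen rearrangement: the [3,3] shift delivers the allyl group to C6, the only ortho position of O5 that bears hydrogen, and tautomerisation of the dienone restores the chelated phenol. The simple allyl group arrives without allylic transposition problems, so ring A is fixed as 5-OH, 6-allyl, 7-OMe.

**Step 4**
Reactants: 8 6-allyl-5-hydroxy-7-methoxy-4H-chromen-4-one; 9 chloromethyl methyl ether
Product: 10 6-allyl-7-methoxy-5-(methoxymethoxy)-4H-chromen-4-one
Conditions: NaH (1.3 equiv), 9 (1.5 equiv), DMF, 0 °C to rt
Reagents that add atoms: chloromethyl methyl ether (9), COCCl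
Why: O-Alkylation of the sodium phenoxide (MOM protection); a full equivalent of strong base is used because the 5-OH is chelated and flanked by the allyl group.

**Step 5**
Reactants: 11 2-methoxy-4-(4,4,5,5-tetramethyl-1,3,2-dioxaborolan-2-yl)phenol; 9 chloromethyl methyl ether
Product: 12 2-[3-methoxy-4-(methoxymethoxy)phenyl]-4,4,5,5-tetramethyl-1,3,2-dioxaborolane
Conditions: 9 (1.3 equiv), iPr2NEt (2 equiv), CH2Cl2, 0 °C to rt
Reagents that add atoms: chloromethyl methyl ether (9), COCCl
Why: MOM protection of the phenol under amine base; the pinacol boronate is inert to these conditions.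

**Step 6**
Reactants: 10 6-allyl-7-methoxy-5-(methoxymethoxy)-4H-chromen-4-one; 12 2-[3-methoxy-4-(methoxymethoxy)phenyl]-4,4,5,5-tetramethyl-1,3,2-dioxaborolane
Product: 13 (2S)-6-allyl-7-methoxy-2-[3-methoxy-4-(methoxymethoxy)phenyl]-5-(methoxymethoxy)chroman-4-one
Conditions: [RhCl(C2H4)2]2 (3 mol %), (S)-MeO-F12-BIPHEP [(S)-6,6'-dimethoxybiphenyl-2,2'-diylbis(bis(3,4,5-trifluorophenyl)phosphine)] (6.6 mol %), 12 (2.5 equiv), aq. KOH (0.5 equiv), 1,4-dioxane/H2O (10:1), 35 °C
Reagents that add atoms: none
Why: The hydroxo-rhodium(I) bisphosphine complex takes the aryl group from the hydroxide-activated boronate; the aryl-rhodium species binds the C2=C3 bond of 10 and inserts it, placing the aryl on C2 and rhodium on C3 as an oxa-π-allyl (rhodium enolate), which water protonates to release the ketone and regenerate Rh–OH. The closest known reaction type is the Hayashi–Miyaura rhodium-catalysed asymmetric 1,4-addition of arylboron reagents to enones, which is established for chromones, 5,7-dioxygenated ones included. No ring is closed; the bond formed is C2–C1'. The single new stereocentre, C2, is controlled by the catalyst alone, because 10 is flat and achiral; the (S)-ligand is expected to deliver the aryl to the face that gives (2S). The step needs 1,4- over 1,2-addition, which the vinylogous ester polarisation and the 5-OMOM group flanking the C4 carbonyl should secure. It needs the allyl group to stay untouched, which holds because an unactivated terminal olefin does not insert into the aryl–rhodium bond under these conditions. It needs 13 to keep its configuration, which the electron-rich 5,7-dioxygenated phenoxide (a poor leaving group for E1cB opening), the sub-stoichiometric base and the low temperature should ensure. The excess of 12 covers protodeboronation of the electron-rich aryl group.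

**Step 7**
Reactants: 13 (2S)-6-allyl-7-methoxy-2-[3-methoxy-4-(methoxymethoxy)phenyl]-5-(methoxymethoxy)chroman-4-one; 14 3-phenyl-2-(phenylsulfonyl)oxaziridine
Product: 16 (2R,3R)-6-allyl-3-hydroxy-7-methoxy-2-[3-methoxy-4-(methoxymethoxy)phenyl]-5-(methoxymethoxy)chroman-4-one, via sodium enolate 15 (not isolated)
Conditions: NaHMDS (1.2 equiv), THF, −78 °C; 14 (1.5 equiv), −78 °C; AcOH, −78 °C
Reagents that add atoms: 3-phenyl-2-(phenylsulfonyl)oxaziridine (14), O=S(=O)(c1ccccc1)N1OC1c1ccccc1
Why: Enolate hydroxylation with an N-sulfonyloxaziridine: the oxygen is transferred to C3 of the sodium enolate on the face opposite to the C2 aryl group, which gives the trans (3R) alcohol, also the more stable diastereomer, and the reagent does not epoxidise the allyl group at −78 °C. C2 is untouched; its descriptor changes from S to R only because C3 now outranks the aryl group.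

**Step 8**
Reactants: 16 (2R,3R)-6-allyl-3-hydroxy-7-methoxy-2-[3-methoxy-4-(methoxymethoxy)phenyl]-5-(methoxymethoxy)chroman-4-one
Product: 17 (2R,3R)-6-allyl-3,5-dihydroxy-2-(4-hydroxy-3-methoxyphenyl)-7-methoxychroman-4-one
Conditions: 3 M HCl/MeOH (1:5), 45 °C
Reagents that add atoms: none
Why: Acid-catalysed acetal exchange removes both MOM ethers (the chelation-assisted 5-O ether first). No phenoxide is formed, so neither the quinone-methide nor the E1cB pathway is open to C2 and C3, and the terminal allyl group cannot cyclise onto the 5-OH under these conditions.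

**Step 9**
Reactants: 17 (2R,3R)-6-allyl-3,5-dihydroxy-2-(4-hydroxy-3-methoxyphenyl)-7-methoxychroman-4-one; 18 2-methyl-2-butene
Product: 19 (2R,3R)-3,5-dihydroxy-2-(4-hydroxy-3-methoxyphenyl)-7-methoxy-6-(3-methylbut-2-en-1-yl)chroman-4-one
Conditions: second-generation Grubbs catalyst (5 mol %), 18/CH2Cl2 (1:2), 40 °C (sealed tube)
Reagents that add atoms: 2-methyl-2-butene (18), CC=C(C)C
Why: Olefin cross-metathesis of the terminal allyl group with a large excess of the trisubstituted olefin converts CH=CH2 into CH=C(CH3)2 with loss of propene. The conditions are neutral, tolerate phenols, ketone and secondary alcohol, and leave C2 and C3 untouched.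

## Compound list

1 | 2',6'-dihydroxy-4'-methoxyacetophenone | CC(=O)c1c(O)cc(OC)cc1O | starting material
2 | N,N-dimethylformamide dimethyl acetal | COC(OC)N(C)C | starting material
3 | (E)-1-(2,6-dihydroxy-4-methoxyphenyl)-3-(dimethylamino)prop-2-en-1-one | CN(C)/C=C/C(=O)c1c(O)cc(OC)cc1O | intermediate
4 | 5-hydroxy-7-methoxy-4H-chromen-4-one | COc1cc(O)c2c(c1)OC=CC2=O | intermediate
5 | allyl bromide | C=CCBr | starting material
6 | 5-(allyloxy)-7-methoxy-4H-chromen-4-one | COc1cc(OCC=C)c2c(c1)OC=CC2=O | intermediate
7 | 6-allyl-7-methoxy-4H-chromene-4,5(6H)-dione | COC1=CC2=C(C(=O)C1CC=C)C(=O)C=CO2 | intermediate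
8 | 6-allyl-5-hydroxy-7-methoxy-4H-chromen-4-one | COc1cc2c(c(O)c1CC=C)C(=O)C=CO2 | intermediate
9 | chloromethyl methyl ether | COCCl | starting material
10 | 6-allyl-7-methoxy-5-(methoxymethoxy)-4H-chromen-4-one | COCOc1c(CC=C)c(OC)cc2c1C(=O)C=CO2 | intermediate
11 | 2-methoxy-4-(4,4,5,5-tetramethyl-1,3,2-dioxaborolan-2-yl)phenol | COc1cc(B2OC(C)(C)C(C)(C)O2)ccc1O | starting material
12 | 2-[3-methoxy-4-(methoxymethoxy)phenyl]-4,4,5,5-tetramethyl-1,3,2-dioxaborolane | COCOc1ccc(B2OC(C)(C)C(C)(C)O2)cc1OC | intermediate
13 | (2S)-6-allyl-7-methoxy-2-[3-methoxy-4-(methoxymethoxy)phenyl]-5-(methoxymethoxy)chroman-4-one | COc1cc([C@H]2Oc3cc(OC)c(CC=C)c(OCOC)c3C(=O)C2)ccc1OCOC | intermediate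
14 | 3-phenyl-2-(phenylsulfonyl)oxaziridine | O=S(=O)(c1ccccc1)N1OC1c1ccccc1 | starting material
15 | sodium (2S)-6-allyl-7-methoxy-2-[3-methoxy-4-(methoxymethoxy)phenyl]-5-(methoxymethoxy)-2H-chromen-4-olate | COc1cc([C@H]2Oc3cc(OC)c(CC=C)c(OCOC)c3C([O-])=C2)ccc1OCOC.[Na+] | intermediate
16 | (2R,3R)-6-allyl-3-hydroxy-7-methoxy-2-[3-methoxy-4-(methoxymethoxy)phenyl]-5-(methoxymethoxy)chroman-4-one | COc1cc([C@H]2Oc3cc(OC)c(CC=C)c(OCOC)c3C(=O)[C@@H]2O)ccc1OCOC | intermediate
17 | (2R,3R)-6-allyl-3,5-dihydroxy-2-(4-hydroxy-3-methoxyphenyl)-7-methoxychroman-4-one | COc1cc([C@H]2Oc3cc(OC)c(CC=C)c(O)c3C(=O)[C@@H]2O)ccc1O | intermediate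
18 | 2-methyl-2-butene | CC=C(C)C | starting material
19 | (2R,3R)-3,5-dihydroxy-2-(4-hydroxy-3-methoxyphenyl)-7-methoxy-6-(3-methylbut-2-en-1-yl)chroman-4-one | COc1cc([C@H]2Oc3cc(OC)c(CC=C(C)C)c(O)c3C(=O)[C@@H]2O)ccc1O | target

## Step count and least certain steps

Total step count: 9. Longest linear sequence: 8 steps (steps 1 to 4 and 6 to 9); step 5 is the one-step side branch.

**Step 6 (key step).** Three things may go wrong. Transmetalation of the pinacol boronate and insertion of a doubly donor-substituted vinylogous ester may be slow, so that protodeboronation of the electron-rich aryl group outruns the addition. The product may lose enantiomeric purity by base-induced ring opening and reclosure at O1–C2. The sense of induction may be opposite to the one assumed, which is answered by the other ligand enantiomer.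

The fallback sets out from 10 and comes back at 13.
- Aqueous NaOH in EtOH at reflux should cleave the pyranone (hydroxide addition at C2, ring opening, loss of formate) to the o-hydroxyacetophenone 1-[3-allyl-6-hydroxy-4-methoxy-2-(methoxymethoxy)phenyl]ethan-1-one F1, in which the two ring-A oxygens stay differentiated.
- Claisen–Schmidt condensation (KOH, EtOH) with 3-methoxy-4-(methoxymethoxy)benzaldehyde F2, made from vanillin and 9, should give the chalcone (E)-1-[3-allyl-6-hydroxy-4-methoxy-2-(methoxymethoxy)phenyl]-3-[3-methoxy-4-(methoxymethoxy)phenyl]prop-2-en-1-one F3.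
- NaOAc in EtOH at reflux should close F3 by oxa-Michael addition of its one free hydroxyl to the racemic flavanone 6-allyl-7-methoxy-2-[3-methoxy-4-(methoxymethoxy)phenyl]-5-(methoxymethoxy)chroman-4-one F4.
- Kinetic resolution by Ru(II)–TsDPEN transfer hydrogenation (HCO2H/Et3N), with the catalyst enantiomer for which the (2R)-ketone reacts faster, should leave 13 and turn the other enantiomer into the cis-flavanol (2R,4R)-6-allyl-7-methoxy-2-[3-methoxy-4-(methoxymethoxy)phenyl]-5-(methoxymethoxy)chroman-4-ol F5, which is removed by chromatography.

**Step 7.** The enolate may open at O1–C2 by E1cB before it is oxidised, which would racemise C2 and divert material to the chalcone. It may add to the sulfonimine by-product. Over-oxidation toward the flavonol and incomplete facial selectivity are further risks.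

The fallback sets out from 13 and comes back at 17.
- Soft enolisation (TBSOTf, Et3N, CH2Cl2, −78 to 0 °C) should give the silyl enol ether tert-butyl{[(2S)-6-allyl-7-methoxy-2-[3-methoxy-4-(methoxymethoxy)phenyl]-5-(methoxymethoxy)-2H-chromen-4-yl]oxy}dimethylsilane F6 without a free enolate.
- Rubottom oxidation with dimethyldioxirane (1.05 equiv, acetone/CH2Cl2, −78 °C) should epoxidise the electron-rich enol ether anti to the C2 aryl group much faster than the monosubstituted allyl olefin. Opening of the silyloxy epoxide with silyl shift gives the silyl ether (2R,3R)-6-allyl-3-[(tert-butyldimethylsilyl)oxy]-7-methoxy-2-[3-methoxy-4-(methoxymethoxy)phenyl]-5-(methoxymethoxy)chroman-4-one F7.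
- The acid of step 8 removes the silyl group together with the MOM ethers.

**Step 9.** Ruthenium hydride species may move the double bond of the o-allylphenol into conjugation before metathesis. The chelating α-ketol and phenols may slow the catalyst, and conversion to the trisubstituted olefin may stay incomplete.

The fallback sets out from 10 and comes back at 19.
- The same cross-metathesis with 18 is run on the protected, achiral chromone to give 7-methoxy-5-(methoxymethoxy)-6-(3-methylbut-2-en-1-yl)-4H-chromen-4-one F8.
- The conditions of step 6 then give the flavanone (2S)-7-methoxy-2-[3-methoxy-4-(methoxymethoxy)phenyl]-5-(methoxymethoxy)-6-(3-methylbut-2-en-1-yl)chroman-4-one F9.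
- The conditions of step 7, whose oxidant spares the prenyl olefin, give the alcohol (2R,3R)-3-hydroxy-7-methoxy-2-[3-methoxy-4-(methoxymethoxy)phenyl]-5-(methoxymethoxy)-6-(3-methylbut-2-en-1-yl)chroman-4-one F10.
- The acid of step 8, applied at the lowest workable temperature because the prenyl group is now present, gives 19.

**Step 3.** The allyl group may migrate to the ring-fusion carbon C4a and on to C8 by a Cope shift (para-Claisen course). The chromone may decompose at 200 °C, and the o-allylphenol formed may cyclise.

The fallback sets out from 4 and comes back at 8.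
- Iodination with benzyltrimethylammonium dichloroiodate and CaCO3 in CH2Cl2/MeOH is expected to take place ortho to the chelated 5-OH and give 5-hydroxy-6-iodo-7-methoxy-4H-chromen-4-one F11.
- Stille coupling with allyltributylstannane (Pd(PPh3)4, DMF, 90 °C) then gives 8.

## Further compounds

F1 | step 6 | 1-[3-allyl-6-hydroxy-4-methoxy-2-(methoxymethoxy)phenyl]ethan-1-one | CC(=O)c1c(O)cc(OC)c(CC=C)c1OCOC
F2 | step 6 | 3-methoxy-4-(methoxymethoxy)benzaldehyde | COCOc1ccc(C=O)cc1OC
F3 | step 6 | (E)-1-[3-allyl-6-hydroxy-4-methoxy-2-(methoxymethoxy)phenyl]-3-[3-methoxy-4-(methoxymethoxy)phenyl]prop-2-en-1-one | COCOc1ccc(/C=C/C(=O)c2c(O)cc(OC)c(CC=C)c2OCOC)cc1OC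
F4 | step 6 | racemic 6-allyl-7-methoxy-2-[3-methoxy-4-(methoxymethoxy)phenyl]-5-(methoxymethoxy)chroman-4-one | COc1cc(C2Oc3cc(OC)c(CC=C)c(OCOC)c3C(=O)C2)ccc1OCOC
F5 | step 6 | (2R,4R)-6-allyl-7-methoxy-2-[3-methoxy-4-(methoxymethoxy)phenyl]-5-(methoxymethoxy)chroman-4-ol | COc1cc([C@@H]2Oc3cc(OC)c(CC=C)c(OCOC)c3[C@H](O)C2)ccc1OCOC
F6 | step 7 | tert-butyl{[(2S)-6-allyl-7-methoxy-2-[3-methoxy-4-(methoxymethoxy)phenyl]-5-(methoxymethoxy)-2H-chromen-4-yl]oxy}dimethylsilane | COc1cc([C@H]2Oc3cc(OC)c(CC=C)c(OCOC)c3C(O[Si](C)(C)C(C)(C)C)=C2)ccc1OCOC
F7 | step 7 | (2R,3R)-6-allyl-3-[(tert-butyldimethylsilyl)oxy]-7-methoxy-2-[3-methoxy-4-(methoxymethoxy)phenyl]-5-(methoxymethoxy)chroman-4-one | COc1cc([C@H]2Oc3cc(OC)c(CC=C)c(OCOC)c3C(=O)[C@@H]2O[Si](C)(C)C(C)(C)C)ccc1OCOC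
F8 | step 9 | 7-methoxy-5-(methoxymethoxy)-6-(3-methylbut-2-en-1-yl)-4H-chromen-4-one | COCOc1c(CC=C(C)C)c(OC)cc2c1C(=O)C=CO2
F9 | step 9 | (2S)-7-methoxy-2-[3-methoxy-4-(methoxymethoxy)phenyl]-5-(methoxymethoxy)-6-(3-methylbut-2-en-1-yl)chroman-4-one | COc1cc([C@H]2Oc3cc(OC)c(CC=C(C)C)c(OCOC)c3C(=O)C2)ccc1OCOC
F10 | step 9 | (2R,3R)-3-hydroxy-7-methoxy-2-[3-methoxy-4-(methoxymethoxy)phenyl]-5-(methoxymethoxy)-6-(3-methylbut-2-en-1-yl)chroman-4-one | COc1cc([C@H]2Oc3cc(OC)c(CC=C(C)C)c(OCOC)c3C(=O)[C@@H]2O)ccc1OCOC
F11 | step 3 | 5-hydroxy-6-iodo-7-methoxy-4H-chromen-4-one | COc1cc2c(c(O)c1I)C(=O)C=CO2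
A1 | alternative 1 | (E)-1-[3-allyl-4-methoxy-2,6-bis(methoxymethoxy)phenyl]-3-[3-methoxy-4-(methoxymethoxy)phenyl]prop-2-en-1-one | COCOc1ccc(/C=C/C(=O)c2c(OCOC)cc(OC)c(CC=C)c2OCOC)cc1OC
A2 | alternative 1 | [3-allyl-4-methoxy-2,6-bis(methoxymethoxy)phenyl]{(2R,3S)-3-[3-methoxy-4-(methoxymethoxy)phenyl]oxiran-2-yl}methanone | O=C(c1c(OCOC)cc(OC)c(CC=C)c1OCOC)[C@@H]2O[C@H]2c3ccc(OCOC)c(OC)c3
A3 | alternative 2 | 3-allyl-4-methoxy-2-(methoxymethoxy)-6-{1-[3-methoxy-4-(methoxymethoxy)phenyl]-2-oxoethoxy}benzaldehyde | O=Cc1c(OC(C=O)c2ccc(OCOC)c(OC)c2)cc(OC)c(CC=C)c1OCOC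
A4 | alternative 3 | 4-allyl-3-methoxy-5-(methoxymethoxy)phenol | COCOc1cc(O)cc(OC)c1CC=C
A5 | alternative 3 | methyl (2R,3S)-3-[3-methoxy-4-(methoxymethoxy)phenyl]oxirane-2-carboxylate | COC(=O)[C@@H]1O[C@H]1c2ccc(OCOC)c(OC)c2
A6 | alternative 3 | methyl (2R,3R)-3-[4-allyl-3-methoxy-5-(methoxymethoxy)phenoxy]-2-hydroxy-3-[3-methoxy-4-(methoxymethoxy)phenyl]propanoate | COC(=O)[C@H](O)[C@H](Oc1cc(OC)c(CC=C)c(OCOC)c1)c2ccc(OCOC)c(OC)c2
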